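Retrosynthesis: 15 ⇒ 12 by late C-2/C-3 desaturation (selenoxide elimination); C-5 is quaternary, so the enone can form only in this direction.
12 ⇒ 11: the only ring is closed by a polyketide-type 6-enolexo aldol of the methyl-ketone carbon C-6 onto the acyl ketone C-5, keeping the aldol hydroxyl and setting C-5 cis to the C-4 hydroxyl.
11 ⇒ 9 + 10: asymmetric Michael addition of a hydroxymethyl ketone (through its carbinol carbon) to methyl vinyl ketone sets C-4; addition and ring closure share one flask, with no protecting groups.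
9 ⇒ 4 + 5: one-carbon homologation of the fatty acid to RCOCH2OH.
4 ⇒ 1 + 2: acetylide alkylation, then dissolving-metal reduction to the E-alkene.

Assumption: the ring is taken to arise in nature, as for the co-occurring cardanols, from a fatty-acyl-primed polyketide by intramolecular aldol of the terminal acetate carbon onto the acyl ketone, here with the aldol hydroxyl retained.

Ring numbering used below: C-1 carbonyl, C-2/C-3 alkene, C-4 secondary carbinol, C-5 tertiary carbinol, C-6 methylene. The target is (4R,5S), a cis-diol.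

Step 1
Reactants: 1 16-bromohexadecanoic acid; 2 but-1-yne
Product: 3 icos-17-ynoic acid
Conditions: 2 (3.5 equiv), n-BuLi (3.2 equiv), THF–DMPU, −78 °C; then 1, −78 °C to rt, 16 h; aq HCl
Reagents that add atoms: none
Why: SN2 alkylation of lithium but-1-ynide (acetylide alkylation) on the primary bromide of the in situ lithium carboxylate is clean in a dipolar cosolvent because one extra equivalent of acetylide takes up the acid proton, and no stereocentre is formed.

Step 2
Reactants: 3 icos-17-ynoic acid
Product: 4 (17E)-icos-17-enoic acid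
Conditions: Li (8 equiv), NH3(l)–THF, −33 °C, 3 h; NH4Cl; aq HCl
Reagents that add atoms: none
Why: Dissolving-metal reduction of the isolated internal alkyne goes through the trans vinyl radical/anion and gives the E-alkene only, while the carboxylate is inert to Li/NH3.

Step 3
Reactants: 4 (17E)-icos-17-enoic acid; 5 tris(trimethylsilyloxy)ethene
Product: 9 (18E)-1-hydroxyhenicos-18-en-2-one, via acyl chloride 6 (not isolated), via silylated adduct 7 (not isolated), via keto acid 8 (not isolated)
Conditions: (COCl)2, cat. DMF, CH2Cl2, rt, then evaporate; 5 (2.2 equiv), neat, 95 °C, 4 h; 0.6 M aq HCl, dioxane, 85 °C, 30 min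
Reagents that add atoms: none
Why: Wissner hydroxymethyl ketone synthesis, in which the tris-silyl ketene acetal is C-acylated by the acyl chloride and the resulting α-silyloxy β-keto silyl ester is hydrolysed and decarboxylated by brief warm dilute acid that the isolated E-alkene tolerates.

Step 4
Reactants: 9 (18E)-1-hydroxyhenicos-18-en-2-one; 10 but-3-en-2-one
Product: 12 (3S,4R)-3,4-dihydroxy-3-[(16E)-nonadec-16-en-1-yl]cyclohexan-1-one, via hydroxy diketone 11 (not isolated)
Conditions: 10 (1.2 equiv), Et2Zn (10 mol%), (S,S)-3,3''-[oxybis(methylene)]bis(1,1'-binaphthalene-2,2'-diol) [(S,S)-linked-BINOL] (2.5 mol%), 3 Å molecular sieves, THF, 4 °C, 16 h; evaporate volatiles; L-proline (30 mol%), DMF–CHCl3, rt, 48 h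
Reagents that add atoms: none
Why: Proposed new method: Et2Zn and the (S,S)-ligand turn 9 into a chelated zinc enediolate that adds through its carbinol carbon to 10 (closest known reaction: the Et2Zn/linked-BINOL direct Michael addition of aryl hydroxymethyl ketones to vinyl ketones, in which this ligand gives 2R adducts), which sets C-4 as R in 11, and L-proline then forms the terminal enamine of the unhindered methyl ketone, which attacks the hydrogen-bonded α-hydroxy ketone in a chair-like 6-enolexo intramolecular aldol (closest known reaction: the Hajos–Parrish ketol cyclisation, where L-proline gives the same absolute sense at the carbinol carbon) with the chain equatorial and the new hydroxyl cis to the C-4 hydroxyl, so that C-5 is set as S and the aldol hydroxyl is retained as in the polyketide ring closure.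

Step 5
Reactants: 12 (3S,4R)-3,4-dihydroxy-3-[(16E)-nonadec-16-en-1-yl]cyclohexan-1-one
Product: 15 (4R,5S)-4,5-dihydroxy-5-[(16E)-nonadec-16-en-1-yl]cyclohex-2-en-1-one, via selenide 13 (not isolated), via selenoxide 14 (not isolated)
Conditions: N-(phenylseleno)phthalimide (1.1 equiv), (S)-1,1,1-trifluoro-N-(pyrrolidin-2-ylmethyl)methanesulfonamide (10 mol%), CH2Cl2, rt; then 3-chloroperoxybenzoic acid (1.3 equiv), −78 °C; i-Pr2NH, −78 to 0 °C
Reagents that add atoms: none
Why: Enamine-mediated α-selenenylation occurs at C-2, the α-carbon remote from the quaternary carbinol, and the selenoxide formed at −78 °C (where the peracid oxidises selenium far faster than the isolated alkene) undergoes Reich–Sharpless syn-elimination that can only give the C-2/C-3 enone, leaving both stereocentres untouched.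

Compound list
1 | 16-bromohexadecanoic acid | OC(=O)CCCCCCCCCCCCCCCBr | starting material
2 | but-1-yne | CCC#C | starting material
3 | icos-17-ynoic acid | CCC#CCCCCCCCCCCCCCCCC(=O)O | intermediate
4 | (17E)-icos-17-enoic acid | CC/C=C/CCCCCCCCCCCCCCCC(=O)O | intermediate
5 | tris(trimethylsilyloxy)ethene | C[Si](C)(C)OC=C(O[Si](C)(C)C)O[Si](C)(C)C | starting material
6 | (17E)-icos-17-enoyl chloride | CC/C=C/CCCCCCCCCCCCCCCC(Cl)=O | intermediate
7 | trimethylsilyl (19E)-3-oxo-2-(trimethylsilyloxy)docos-19-enoate | CC/C=C/CCCCCCCCCCCCCCCC(=O)C(O[Si](C)(C)C)C(=O)O[Si](C)(C)C | intermediate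
8 | (19E)-2-hydroxy-3-oxodocos-19-enoic acid | CC/C=C/CCCCCCCCCCCCCCCC(=O)C(O)C(=O)O | intermediate
9 | (18E)-1-hydroxyhenicos-18-en-2-one | CC/C=C/CCCCCCCCCCCCCCCC(=O)CO | intermediate
10 | but-3-en-2-one | CC(=O)C=C | starting material
11 | (5R,22E)-5-hydroxypentacos-22-ene-2,6-dione | CC/C=C/CCCCCCCCCCCCCCCC(=O)[C@H](O)CCC(C)=O | intermediate
12 | (3S,4R)-3,4-dihydroxy-3-[(16E)-nonadec-16-en-1-yl]cyclohexan-1-one | CC/C=C/CCCCCCCCCCCCCCC[C@]1(O)CC(=O)CC[C@H]1O | intermediate
13 | (4R,5S)-4,5-dihydroxy-5-[(16E)-nonadec-16-en-1-yl]-2-(phenylselanyl)cyclohexan-1-one (C-2 epimers) | CC/C=C/CCCCCCCCCCCCCCC[C@]1(O)CC(=O)C([Se]c2ccccc2)C[C@H]1O | intermediate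
14 | (4R,5S)-4,5-dihydroxy-5-[(16E)-nonadec-16-en-1-yl]-2-(phenylseleninyl)cyclohexan-1-one (C-2 epimers) | CC/C=C/CCCCCCCCCCCCCCC[C@]1(O)CC(=O)C([Se](=O)c2ccccc2)C[C@H]1O | intermediate
15 | (4R,5S)-4,5-dihydroxy-5-[(16E)-nonadec-16-en-1-yl]cyclohex-2-en-1-one | CC/C=C/CCCCCCCCCCCCCCC[C@]1(O)CC(=O)C=C[C@H]1O | target

Total step count: 5. Longest linear sequence: 5 (1 → 3 → 4 → 9 → 12 → 15).

Steps most likely to fail

Step 4 is the most exposed. The zinc-catalysed Michael addition has direct precedent only for aryl hydroxymethyl ketones, so the enantioselectivity with the alkyl ketone 9 may fall short; the sense of induction and the match with L-proline are assigned by analogy and recalled from the literature, not checked against it. The proline closure may also give some trans-diol or dehydrated enone. If needed, the two stages can be run with isolation of 11. The fallback sets out from 9 and comes back at 12, and moves stereocontrol to a classical resolution: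
- Et3N-catalysed Michael addition of 9 to 10 gives the hydroxy diketone as the racemate, that is 11 together with (5S,22E)-5-hydroxypentacos-22-ene-2,6-dione F1.
- DL-proline closes it to the racemic cis-ketol, that is 12 together with (3R,4S)-3,4-dihydroxy-3-[(16E)-nonadec-16-en-1-yl]cyclohexan-1-one F2.
- Esterification of the secondary hydroxyl with (S)-2-methoxy-2-phenylacetic acid (N-ethyl-N'-(3-dimethylaminopropyl)carbodiimide hydrochloride, 4-(dimethylamino)pyridine, CH2Cl2) gives two diastereomeric esters, separated on silica: (1R,2S)-2-hydroxy-2-[(16E)-nonadec-16-en-1-yl]-4-oxocyclohexyl (2S)-2-methoxy-2-phenylacetate F3 and (1S,2R)-2-hydroxy-2-[(16E)-nonadec-16-en-1-yl]-4-oxocyclohexyl (2S)-2-methoxy-2-phenylacetate F4.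
- Methanolysis of F3 (K2CO3, MeOH, 0 °C) returns 12.

Step 5 is second. The amine catalyst could trigger loss of the tertiary aldol hydroxyl, or selenenylation could go partly to C-6, where no elimination is possible. The fallback sets out from 12 and comes back at 15, and uses silyl enol ether chemistry instead:
- Exhaustive silylation with Me3SiOTf/Et3N (CH2Cl2, 0 °C) gives (4R,5S)-5-[(16E)-nonadec-16-en-1-yl]-1,4,5-tris(trimethylsilyloxy)cyclohex-1-ene F5, the enol ether forming away from the quaternary carbon.
- Saegusa–Ito oxidation with Pd(OAc)2 (1.1 equiv, MeCN, rt) gives (4R,5S)-5-[(16E)-nonadec-16-en-1-yl]-4,5-bis(trimethylsilyloxy)cyclohex-2-en-1-one F6.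
- HF·pyridine (THF, 0 °C) removes both silyl ethers to give 15.

Step 3 is third. The neat thermal acylation of the ketene acetal with a waxy long-chain acyl chloride may be sluggish, and the hot acid step could cost material. The fallback sets out from 4 and comes back at 9, and swaps the ketene-acetal homologation for diazoketone chemistry:
- Acid 4 is converted to acyl chloride 6 as before and added to excess ethereal diazomethane at 0 °C to give (18E)-1-diazohenicos-18-en-2-one F7.
- Hydrolysis of F7 with dilute H2SO4 in dioxane at 60 °C gives 9.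

Further compounds
F1 | step 4 | (5S,22E)-5-hydroxypentacos-22-ene-2,6-dione | CC/C=C/CCCCCCCCCCCCCCCC(=O)[C@@H](O)CCC(C)=O
F2 | step 4 | (3R,4S)-3,4-dihydroxy-3-[(16E)-nonadec-16-en-1-yl]cyclohexan-1-one | CC/C=C/CCCCCCCCCCCCCCC[C@@]1(O)CC(=O)CC[C@@H]1O
F3 | step 4 | (1R,2S)-2-hydroxy-2-[(16E)-nonadec-16-en-1-yl]-4-oxocyclohexyl (2S)-2-methoxy-2-phenylacetate | CC/C=C/CCCCCCCCCCCCCCC[C@]1(O)CC(=O)CC[C@H]1OC(=O)[C@@H](OC)c1ccccc1
F4 | step 4 | (1S,2R)-2-hydroxy-2-[(16E)-nonadec-16-en-1-yl]-4-oxocyclohexyl (2S)-2-methoxy-2-phenylacetate | CC/C=C/CCCCCCCCCCCCCCC[C@@]1(O)CC(=O)CC[C@@H]1OC(=O)[C@@H](OC)c1ccccc1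
F5 | step 5 | (4R,5S)-5-[(16E)-nonadec-16-en-1-yl]-1,4,5-tris(trimethylsilyloxy)cyclohex-1-ene | CC/C=C/CCCCCCCCCCCCCCC[C@]1(O[Si](C)(C)C)CC(O[Si](C)(C)C)=CC[C@H]1O[Si](C)(C)C
F6 | step 5 | (4R,5S)-5-[(16E)-nonadec-16-en-1-yl]-4,5-bis(trimethylsilyloxy)cyclohex-2-en-1-one | CC/C=C/CCCCCCCCCCCCCCC[C@]1(O[Si](C)(C)C)CC(=O)C=C[C@H]1O[Si](C)(C)C
F7 | step 3 | (18E)-1-diazohenicos-18-en-2-one | CC/C=C/CCCCCCCCCCCCCCCC(=O)C=[N+]=[N-]
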